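**Retrosynthetic overview**
- The target is the 3α,8α,12,20-tetraacetate of a labd-14-ene-3,8,12,13,20-pentol. It is traced back to a 13-O-PMB tetraol, made by one LiAlH4 reduction of an 8α,17-epoxy C20 ester, which comes from a labda-8(17),14-diene decalin after inversion at C3.
- The strategy rests on C20, the oxidised carbon on the ring-fusion atom C10. C10 is where the two ring-forming bonds meet: C4–C5 of ring A ends there and C9–C10 of ring B starts there. With C20 carried as an ester, C5=C10 is an enoate that accepts the C4 radical at C5 and passes on an electrophilic C10 radical.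
- Both rings are disconnected at once to an acyclic (2Z,6E)-epoxy-enoate. A Cp2TiCl radical cascade closes ring A first (C4–C5) and ring B second (C9–C10); no ring of the skeleton exists before it.
- The chain is cut at C5=C10 (Ando olefination, phosphonate carrying the C3 oxirane) and at C9–C11 (alkenylalanate opening of a C11–C16 oxirane).
- C12 comes from (R)-glycerate, C13 from a chelation-controlled MeMgBr addition, and C3 from a Shi epoxidation.

Key step: step 15

Remark: labdane numbering (C1–C20) is used for every intermediate, acyclic ones included, and α/β refer to the usual labdane drawing with C20 on C10 as β; the target is then (12R,13S)-13-hydroxylabd-14-ene-3α,8α,12,20-tetrayl tetraacetate (3R,5R,8R,9R,10R,12R,13S).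

**Route**

Step 1
Reactants: 1 methyl (R)-2,2-dimethyl-1,3-dioxolane-4-carboxylate
Product: 2 (R)-N-methoxy-N,2,2-trimethyl-1,3-dioxolane-4-carboxamide
Conditions: MeNH(OMe)·HCl, i-PrMgCl, THF, −20 °C
Reagents that add atoms: N,O-dimethylhydroxylamine hydrochloride, CNOC.Cl
Why: the chloromagnesium amide of N,O-dimethylhydroxylamine should convert the methyl ester directly into the Weinreb amide at low temperature without touching the acetonide or the α-stereocentre (Weinreb amide formation).

Step 2
Reactants: 2 (R)-N-methoxy-N,2,2-trimethyl-1,3-dioxolane-4-carboxamide; 3 vinylmagnesium bromide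
Product: 4 (R)-1-(2,2-dimethyl-1,3-dioxolan-4-yl)prop-2-en-1-one
Conditions: THF, −78 to 0 °C; inverse quench into cold aq. KHSO4/Et2O; used crude
Reagents that add atoms: none
Why: the Weinreb amide holds the tetrahedral magnesium chelate until the quench so that only one vinyl group adds (Weinreb ketone synthesis), and the acidic inverse quench protonates the released MeNHOMe before it can add to the enone.

Step 3
Reactants: 4 (R)-1-(2,2-dimethyl-1,3-dioxolan-4-yl)prop-2-en-1-one
Product: 5 (S)-2-[(R)-2,2-dimethyl-1,3-dioxolan-4-yl]but-3-en-2-ol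
Conditions: MeMgBr, THF, −78 °C
Reagents that add atoms: methylmagnesium bromide, C[Mg]Br
Why: Grignard 1,2-addition under Cram chelation control, in which magnesium bridges the ketone oxygen and the dioxolane oxygen on C12 and methyl enters on the face of the C12 hydrogen, should set C13 as S; any 13-epimer would be removed by chromatography.

Step 4
Reactants: 5 (S)-2-[(R)-2,2-dimethyl-1,3-dioxolan-4-yl]but-3-en-2-ol
Product: 6 (4R)-4-[(2S)-2-(4-methoxybenzyloxy)but-3-en-2-yl]-2,2-dimethyl-1,3-dioxolane
Conditions: NaH, PMBCl, Bu4NI (cat.), DMF, 0 °C to rt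
Reagents that add atoms: 4-methoxybenzyl chloride, COc1ccc(CCl)cc1
Why: Williamson etherification of the tertiary alkoxide with the reactive benzylic halide (iodide catalysis) should mark the 13-oxygen, the only hydroxyl that stays free in the target, without touching a stereocentre.

Step 5
Reactants: 6 (4R)-4-[(2S)-2-(4-methoxybenzyloxy)but-3-en-2-yl]-2,2-dimethyl-1,3-dioxolane
Product: 7 (2R,3S)-3-(4-methoxybenzyloxy)-3-methylpent-4-ene-1,2-diol
Conditions: AcOH/H2O (4:1), 40 °C
Reagents that add atoms: none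
Why: mild acid hydrolysis of the terminal isopropylidene acetal should free the 11,12-diol, while the tertiary allylic PMB ether, flanked by oxygenated carbons that disfavour ionisation, should persist.

Step 6
Reactants: 7 (2R,3S)-3-(4-methoxybenzyloxy)-3-methylpent-4-ene-1,2-diol
Product: 9 (2R)-2-[(2S)-2-(4-methoxybenzyloxy)but-3-en-2-yl]oxirane, via primary monotosylate 8 (not isolated)
Conditions: NaH, 1-(p-toluenesulfonyl)imidazole, THF, 0 °C to rt
Reagents that add atoms: none
Why: the primary hydroxyl is sulfonylated selectively (the secondary one is next to a quaternary carbon) and the C12 alkoxide then displaces the tosylate at C11 in a 3-exo-tet closure, so the C12–O bond is never broken and C12 stays R.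

Step 7
Reactants: 10 pent-4-yn-1-ol
Product: 11 tert-butyldimethyl(pent-4-yn-1-yloxy)silane
Conditions: TBSCl, imidazole, CH2Cl2, rt
Reagents that add atoms: tert-butyldimethylsilyl chloride, CC(C)(C)[Si](C)(C)Cl
Why: standard silylation removes the acidic hydroxyl, so that only one aluminium centre is present when the alanate is formed in the next step.

Step 8
Reactants: 11 tert-butyldimethyl(pent-4-yn-1-yloxy)silane; 9 (2R)-2-[(2S)-2-(4-methoxybenzyloxy)but-3-en-2-yl]oxirane
Product: 14 (3S,4R,6E)-10-(tert-butyldimethylsilyloxy)-3-(4-methoxybenzyloxy)-3,7-dimethyldeca-1,6-dien-4-ol, via (E)-alkenyldimethylalane 12 (not isolated), via lithium butyl(alkenyl)dimethylalanate 13 (not isolated)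
Conditions: 11 (excess), Me3Al, Cp2ZrCl2 (0.2 equiv), CH2Cl2, rt; volatiles removed; n-BuLi, hexane/THF, −78 to 0 °C; then 9, THF, 0 °C to rt; aq. KNaC4H4O6 work-up
Reagents that add atoms: trimethylaluminium, C[Al](C)C
Why: Zr-catalysed syn-methylalumination (Negishi carboalumination) puts aluminium on the terminal carbon and the new methyl C17 on C8, which fixes the E geometry, and the derived alanate should transfer the alkenyl group with retention to the unhindered CH2 (C11) of the oxirane, forming C9–C11 and leaving C12 and C13 untouched.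

Step 9
Reactants: 14 (3S,4R,6E)-10-(tert-butyldimethylsilyloxy)-3-(4-methoxybenzyloxy)-3,7-dimethyldeca-1,6-dien-4-ol
Product: 15 (3S,4R,6E)-10-(tert-butyldimethylsilyloxy)-3-(4-methoxybenzyloxy)-3,7-dimethyldeca-1,6-dien-4-yl acetate
Conditions: Ac2O, pyridine, DMAP (cat.), CH2Cl2, rt
Reagents that add atoms: acetic anhydride, CC(=O)OC(C)=O
Why: DMAP-catalysed acetylation should cap the hindered secondary 12-hydroxyl with the acyl group that the target carries at that position.

Step 10
Reactants: 15 (3S,4R,6E)-10-(tert-butyldimethylsilyloxy)-3-(4-methoxybenzyloxy)-3,7-dimethyldeca-1,6-dien-4-yl acetate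
Product: 16 (3S,4R,6E)-10-hydroxy-3-(4-methoxybenzyloxy)-3,7-dimethyldeca-1,6-dien-4-yl acetate
Conditions: HF·pyridine, pyridine, THF, 0 °C to rt
Reagents that add atoms: none
Why: buffered fluoride should cleave the primary silyl ether while the acetate and the tertiary PMB ether are inert.

Step 11
Reactants: 16 (3S,4R,6E)-10-hydroxy-3-(4-methoxybenzyloxy)-3,7-dimethyldeca-1,6-dien-4-yl acetate
Product: 17 (3S,4R,6E)-3-(4-methoxybenzyloxy)-3,7-dimethyl-10-oxodeca-1,6-dien-4-yl acetate
Conditions: TEMPO (cat.), PhI(OAc)2, CH2Cl2, rt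
Reagents that add atoms: none
Why: oxoammonium-mediated oxidation should stop cleanly at the C5 aldehyde and tolerates the trisubstituted alkene, the vinyl group, the acetate and the PMB ether.

Step 12
Reactants: 18 5-bromo-2-methylpent-2-ene
Product: 19 (S)-3-(2-bromoethyl)-2,2-dimethyloxirane
Conditions: L-fructose-derived Shi ketone (enantiomer of the D-fructose catalyst, 0.3 equiv), KHSO5 (as Oxone, 2KHSO5·KHSO4·K2SO4), K2CO3, Bu4NHSO4, MeCN/CH2(OMe)2/aq. Na2B4O7 buffer, 0 °C
Reagents that add atoms: potassium peroxymonosulfate, [K+].[O-]S(=O)(=O)OO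
Why: Shi asymmetric epoxidation through a spiro dioxirane transition state; the D-fructose-derived ketone is expected to give the R oxirane of R–CH=CMe2 alkenes, so its enantiomer is used to set C3 as S.

Step 13
Reactants: 19 (S)-3-(2-bromoethyl)-2,2-dimethyloxirane; 20 ethyl 2-(diphenoxyphosphoryl)acetate
Product: 21 ethyl 2-(diphenoxyphosphoryl)-4-[(2S)-3,3-dimethyloxiran-2-yl]butanoate (both configurations at the phosphonate carbon)
Conditions: NaH, DMF, NaI (cat.), 0 to 50 °C
Reagents that add atoms: none
Why: SN2 C-alkylation of the stabilised phosphonoacetate anion by the primary bromide (iodide catalysis) should outpace attack on the trisubstituted oxirane, and the new centre at the phosphonate carbon is destroyed in step 14.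

Step 14
Reactants: 21 ethyl 2-(diphenoxyphosphoryl)-4-[(2S)-3,3-dimethyloxiran-2-yl]butanoate; 17 (3S,4R,6E)-3-(4-methoxybenzyloxy)-3,7-dimethyl-10-oxodeca-1,6-dien-4-yl acetate
Product: 22 ethyl (2Z,6E,9R,10S)-9-acetoxy-2-{2-[(2S)-3,3-dimethyloxiran-2-yl]ethyl}-10-(4-methoxybenzyloxy)-6,10-dimethyldodeca-2,6,11-trienoate
Conditions: NaH, THF, 0 °C; then 17, −78 to 0 °C
Reagents that add atoms: none
Why: in the Ando variant of the Horner–Wadsworth–Emmons olefination the electron-poor aryloxy groups make elimination from the kinetic adduct fast, so the ester should end cis to the aldehyde-derived chain (2Z), which places C20 where the C10 methyl of a farnesyl chain would sit.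

Step 15
Reactants: 22 ethyl (2Z,6E,9R,10S)-9-acetoxy-2-{2-[(2S)-3,3-dimethyloxiran-2-yl]ethyl}-10-(4-methoxybenzyloxy)-6,10-dimethyldodeca-2,6,11-trienoate
Product: 24 ethyl (12R,13S)-12-acetoxy-3β-hydroxy-13-(4-methoxybenzyloxy)labda-8(17),14-dien-20-oate (trans-decalin with H5 α, H9 α and the C10 ester β), via its 3-O-trimethylsilyl ether 23 (not isolated)
Conditions: Cp2TiCl2 (0.2 equiv), Mn powder (8 equiv), Me3SiCl (4 equiv), 2,4,6-collidine (7 equiv), THF, rt, 22 added slowly by syringe pump; then 5% aq. citric acid/THF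
Reagents that add atoms: none
Why: Proposed new method: Cp2TiCl (trivalent titanium) should open the trisubstituted oxirane homolytically to the tertiary C4 radical, which adds to C5, the β-carbon of the Z-enoate (ring A, 6-endo-trig, bond C4–C5), and the resulting electrophilic tertiary C10 α-ester radical then adds to C9 of the electron-rich E-C8=C9 alkene (ring B, 6-endo-trig, bond C9–C10), after which the C8 radical is captured by a second Cp2TiCl and loses a C17 hydrogen by β-hydride elimination to the 8(17)-alkene while Me3SiCl/collidine return the titanium alkoxide and hydride to Cp2TiCl2 for reduction by Mn. The closest known reaction types are the Cp2TiCl-mediated bicyclisation of 2,3-epoxyfarnesyl-type polyenes, the conjugate addition of Cp2TiCl-derived epoxide radicals to α,β-unsaturated esters and the 6-endo closure of α-carbonyl radicals onto trisubstituted alkenes in oxidative polyene cyclisations; what is new is the relay of the radical through an enoate placed inside the chain. C5 is set in a chair transition state for ring A in which the C3 O–Ti group and the C6 chain (trans to C1 on the Z-enoate) are equatorial, so H5 is α when C3 is S; C10 is set by chair closure of ring B with the new C9–C10 bond equatorial to ring A (trans fusion, ester β-axial); C9 follows from the E geometry of C8=C9, which places C11 equatorial (β). The step needs 6-endo regiochemistry twice and a ring-B closure that is faster than reduction of the C10 radical to a titanium enolate: the first is secured by polarity matching (nucleophilic radical to the enoate β-carbon, electrophilic radical to the less substituted alkene terminus, a tertiary radical formed each time), the second by holding Cp2TiCl at a low stationary concentration (0.2 equiv, slow addition of 22). The monosubstituted vinyl group next to quaternary C13 is a poor acceptor for the hindered C8 radical, so the cascade should stop at the bicycle.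

Step 16
Reactants: 24 ethyl (12R,13S)-12-acetoxy-3β-hydroxy-13-(4-methoxybenzyloxy)labda-8(17),14-dien-20-oate
Product: 25 ethyl (12R,13S)-12-acetoxy-13-(4-methoxybenzyloxy)-3-oxolabda-8(17),14-dien-20-oate
Conditions: Dess–Martin periodinane, NaHCO3, CH2Cl2, rt
Reagents that add atoms: none
Why: Dess–Martin oxidation of the hindered secondary 3β-alcohol under buffered conditions should give the 3-ketone without touching the alkenes, esters or the PMB ether.

Step 17
Reactants: 25 ethyl (12R,13S)-12-acetoxy-13-(4-methoxybenzyloxy)-3-oxolabda-8(17),14-dien-20-oate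
Product: 26 ethyl (12R,13S)-12-acetoxy-3α-hydroxy-13-(4-methoxybenzyloxy)labda-8(17),14-dien-20-oate
Conditions: LiBH(s-Bu)3 (L-Selectride), THF, −78 °C; aq. NH4Cl
Reagents that add atoms: none
Why: the bulky hydride should attack the 4,4-dimethyl-3-ketone along the equatorial trajectory and so give the axial 3α-alcohol (3R), and at −78 °C the acetate and the neopentyl ester should not be reduced.

Step 18
Reactants: 26 ethyl (12R,13S)-12-acetoxy-3α-hydroxy-13-(4-methoxybenzyloxy)labda-8(17),14-dien-20-oate
Product: 27 ethyl (12R,13S)-12-acetoxy-8α,17-epoxy-3α-hydroxy-13-(4-methoxybenzyloxy)labd-14-en-20-oate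
Conditions: mCPBA (1.1 equiv), NaHCO3, CH2Cl2, 0 °C
Reagents that add atoms: 3-chloroperoxybenzoic acid, OOC(=O)c1cccc(Cl)c1
Why: in this Prilezhaev epoxidation the electron-rich 1,1-disubstituted C8(17) alkene should react before the vinyl group of the allylic ether, and the peracid should approach the α face because the axial C10 ester shields the β face, which places the oxirane oxygen 8α.

Step 19
Reactants: 27 ethyl (12R,13S)-12-acetoxy-8α,17-epoxy-3α-hydroxy-13-(4-methoxybenzyloxy)labd-14-en-20-oate
Product: 28 (12R,13S)-13-(4-methoxybenzyloxy)labd-14-ene-3α,8α,12,20-tetraol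
Conditions: LiAlH4 (excess), THF, 0 °C (oxirane and acetate), then reflux (ester); aqueous NaOH work-up
Reagents that add atoms: none
Why: hydride should open the oxirane by SN2 attack at the unhindered C17 (C8–O retained, giving 8α-OH with C17 as the β-methyl), reduce the neopentyl ester to the C20 carbinol and cleave the 12-acetate in one operation, with the PMB ether untouched.

Step 20
Reactants: 28 (12R,13S)-13-(4-methoxybenzyloxy)labd-14-ene-3α,8α,12,20-tetraol
Product: 29 (12R,13S)-8α-hydroxy-13-(4-methoxybenzyloxy)labd-14-ene-3α,12,20-triyl triacetate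
Conditions: Ac2O, pyridine, DMAP (cat.), CH2Cl2, rt
Reagents that add atoms: acetic anhydride, CC(=O)OC(C)=O
Why: DMAP-catalysed acetylation should take the primary C20 and the secondary C3 and C12 hydroxyls and leave the tertiary 8-hydroxyl for the more forcing step that follows.

Step 21
Reactants: 29 (12R,13S)-8α-hydroxy-13-(4-methoxybenzyloxy)labd-14-ene-3α,12,20-triyl triacetate
Product: 30 (12R,13S)-13-(4-methoxybenzyloxy)labd-14-ene-3α,8α,12,20-tetrayl tetraacetate
Conditions: AcCl, N,N-dimethylaniline, CH2Cl2, 0 to 40 °C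
Reagents that add atoms: acetyl chloride, CC(Cl)=O
Why: acetyl chloride with the weak base N,N-dimethylaniline is the established way to acylate hindered tertiary carbinols without ionising them, so the 8α-acetate should form with retention and without elimination.

Step 22
Reactants: 30 (12R,13S)-13-(4-methoxybenzyloxy)labd-14-ene-3α,8α,12,20-tetrayl tetraacetate
Product: 31 (12R,13S)-13-hydroxylabd-14-ene-3α,8α,12,20-tetrayl tetraacetate (target CNP0127528.1)
Conditions: DDQ, CH2Cl2/pH 7 phosphate buffer, 0 °C to rt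
Reagents that add atoms: none
Why: oxidative PMB cleavage (hydride abstraction to the benzylic oxocarbenium ion, then hydrolysis) should free the tertiary 13-hydroxyl, since the acetates and the vinyl group are inert to DDQ and no free hydroxyl is present to trap the cation.

**Compound list**
1 | methyl (R)-2,2-dimethyl-1,3-dioxolane-4-carboxylate | COC(=O)[C@H]1COC(C)(C)O1 | starting material
2 | (R)-N-methoxy-N,2,2-trimethyl-1,3-dioxolane-4-carboxamide | CON(C)C(=O)[C@H]1COC(C)(C)O1 | intermediate
3 | vinylmagnesium bromide | C=C[Mg]Br | starting material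
4 | (R)-1-(2,2-dimethyl-1,3-dioxolan-4-yl)prop-2-en-1-one | C=CC(=O)[C@H]1COC(C)(C)O1 | intermediate
5 | (S)-2-[(R)-2,2-dimethyl-1,3-dioxolan-4-yl]but-3-en-2-ol | C=C[C@](C)(O)[C@H]1COC(C)(C)O1 | intermediate
6 | (4R)-4-[(2S)-2-(4-methoxybenzyloxy)but-3-en-2-yl]-2,2-dimethyl-1,3-dioxolane | C=C[C@](C)(OCc1ccc(OC)cc1)[C@H]1COC(C)(C)O1 | intermediate
7 | (2R,3S)-3-(4-methoxybenzyloxy)-3-methylpent-4-ene-1,2-diol | C=C[C@](C)(OCc1ccc(OC)cc1)[C@H](O)CO | intermediate
8 | (2R,3S)-2-hydroxy-3-(4-methoxybenzyloxy)-3-methylpent-4-en-1-yl 4-methylbenzenesulfonate | C=C[C@](C)(OCc1ccc(OC)cc1)[C@H](O)COS(=O)(=O)c1ccc(C)cc1 | intermediate (not isolated)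
9 | (2R)-2-[(2S)-2-(4-methoxybenzyloxy)but-3-en-2-yl]oxirane | C=C[C@](C)(OCc1ccc(OC)cc1)[C@H]1CO1 | intermediate
10 | pent-4-yn-1-ol | C#CCCCO | starting material
11 | tert-butyldimethyl(pent-4-yn-1-yloxy)silane | C#CCCCO[Si](C)(C)C(C)(C)C | intermediate
12 | [(1E)-5-(tert-butyldimethylsilyloxy)-2-methylpent-1-en-1-yl]dimethylalane | C[Al](C)/C=C(\C)CCCO[Si](C)(C)C(C)(C)C | intermediate (not isolated)
13 | lithium butyl[(1E)-5-(tert-butyldimethylsilyloxy)-2-methylpent-1-en-1-yl]dimethylalanate | [Li+].CCCC[Al-](C)(C)/C=C(\C)CCCO[Si](C)(C)C(C)(C)C | intermediate (not isolated)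
14 | (3S,4R,6E)-10-(tert-butyldimethylsilyloxy)-3-(4-methoxybenzyloxy)-3,7-dimethyldeca-1,6-dien-4-ol | CC(C)(C)[Si](C)(C)OCCC/C(C)=C/C[C@@H](O)[C@@](C)(OCc1ccc(OC)cc1)C=C | intermediate
15 | (3S,4R,6E)-10-(tert-butyldimethylsilyloxy)-3-(4-methoxybenzyloxy)-3,7-dimethyldeca-1,6-dien-4-yl acetate | CC(C)(C)[Si](C)(C)OCCC/C(C)=C/C[C@@H](OC(C)=O)[C@@](C)(OCc1ccc(OC)cc1)C=C | intermediate
16 | (3S,4R,6E)-10-hydroxy-3-(4-methoxybenzyloxy)-3,7-dimethyldeca-1,6-dien-4-yl acetate | OCCC/C(C)=C/C[C@@H](OC(C)=O)[C@@](C)(OCc1ccc(OC)cc1)C=C | intermediate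
17 | (3S,4R,6E)-3-(4-methoxybenzyloxy)-3,7-dimethyl-10-oxodeca-1,6-dien-4-yl acetate | O=CCC/C(C)=C/C[C@@H](OC(C)=O)[C@@](C)(OCc1ccc(OC)cc1)C=C | intermediate
18 | 5-bromo-2-methylpent-2-ene | CC(C)=CCCBr | starting material
19 | (S)-3-(2-bromoethyl)-2,2-dimethyloxirane | BrCC[C@@H]1OC1(C)C | intermediate
20 | ethyl 2-(diphenoxyphosphoryl)acetate | CCOC(=O)CP(=O)(Oc1ccccc1)Oc1ccccc1 | starting material
21 | ethyl 2-(diphenoxyphosphoryl)-4-[(2S)-3,3-dimethyloxiran-2-yl]butanoate | CCOC(=O)C(CC[C@@H]1OC1(C)C)P(=O)(Oc1ccccc1)Oc1ccccc1 | intermediate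
22 | ethyl (2Z,6E,9R,10S)-9-acetoxy-2-{2-[(2S)-3,3-dimethyloxiran-2-yl]ethyl}-10-(4-methoxybenzyloxy)-6,10-dimethyldodeca-2,6,11-trienoate | CCOC(=O)/C(CC[C@@H]1OC1(C)C)=C\CC/C(C)=C/C[C@@H](OC(C)=O)[C@@](C)(OCc1ccc(OC)cc1)C=C | intermediate
23 | ethyl (12R,13S)-12-acetoxy-13-(4-methoxybenzyloxy)-3β-(trimethylsilyloxy)labda-8(17),14-dien-20-oate | C=C[C@](C)(OCc1ccc(OC)cc1)[C@@H](C[C@@H]1[C@@]2(C(=O)OCC)CC[C@H](O[Si](C)(C)C)C(C)(C)[C@@H]2CCC1=C)OC(C)=O | intermediate (not isolated)
24 | ethyl (12R,13S)-12-acetoxy-3β-hydroxy-13-(4-methoxybenzyloxy)labda-8(17),14-dien-20-oate | C=C[C@](C)(OCc1ccc(OC)cc1)[C@@H](C[C@@H]1[C@@]2(C(=O)OCC)CC[C@H](O)C(C)(C)[C@@H]2CCC1=C)OC(C)=O | intermediate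
25 | ethyl (12R,13S)-12-acetoxy-13-(4-methoxybenzyloxy)-3-oxolabda-8(17),14-dien-20-oate | C=C[C@](C)(OCc1ccc(OC)cc1)[C@@H](C[C@@H]1[C@@]2(C(=O)OCC)CCC(=O)C(C)(C)[C@@H]2CCC1=C)OC(C)=O | intermediate
26 | ethyl (12R,13S)-12-acetoxy-3α-hydroxy-13-(4-methoxybenzyloxy)labda-8(17),14-dien-20-oate | C=C[C@](C)(OCc1ccc(OC)cc1)[C@@H](C[C@@H]1[C@@]2(C(=O)OCC)CC[C@@H](O)C(C)(C)[C@@H]2CCC1=C)OC(C)=O | intermediate
27 | ethyl (12R,13S)-12-acetoxy-8α,17-epoxy-3α-hydroxy-13-(4-methoxybenzyloxy)labd-14-en-20-oate | C=C[C@](C)(OCc1ccc(OC)cc1)[C@@H](C[C@@H]1[C@@]2(C(=O)OCC)CC[C@@H](O)C(C)(C)[C@@H]2CC[C@]13CO3)OC(C)=O | intermediate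
28 | (12R,13S)-13-(4-methoxybenzyloxy)labd-14-ene-3α,8α,12,20-tetraol | C=C[C@](C)(OCc1ccc(OC)cc1)[C@@H](C[C@@H]1[C@@]2(CO)CC[C@@H](O)C(C)(C)[C@@H]2CC[C@@]1(C)O)O | intermediate
29 | (12R,13S)-8α-hydroxy-13-(4-methoxybenzyloxy)labd-14-ene-3α,12,20-triyl triacetate | C=C[C@](C)(OCc1ccc(OC)cc1)[C@@H](C[C@@H]1[C@@]2(COC(C)=O)CC[C@@H](OC(C)=O)C(C)(C)[C@@H]2CC[C@@]1(C)O)OC(C)=O | intermediate
30 | (12R,13S)-13-(4-methoxybenzyloxy)labd-14-ene-3α,8α,12,20-tetrayl tetraacetate | C=C[C@](C)(OCc1ccc(OC)cc1)[C@@H](C[C@@H]1[C@@]2(COC(C)=O)CC[C@@H](OC(C)=O)C(C)(C)[C@@H]2CC[C@@]1(C)OC(C)=O)OC(C)=O | intermediate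
31 | (12R,13S)-13-hydroxylabd-14-ene-3α,8α,12,20-tetrayl tetraacetate (CNP0127528.1) | C=C[C@](C)(O)[C@@H](C[C@@H]1[C@@]2(COC(C)=O)CC[C@@H](OC(C)=O)C(C)(C)[C@@H]2CC[C@@]1(C)OC(C)=O)OC(C)=O | target

**Step count**
Total: 22 steps. Longest linear sequence: 19 steps (1 to 31 through steps 1–6, 8–11 and 14–22).

**Steps most likely to fail**

1. Step 15 (the step proposed as new). The C10 α-ester radical may be reduced by Cp2TiCl to a titanium enolate and protonated before it closes ring B, so that the cascade stops at a monocyclic ring-A ester. The fallback sets out from 22 and uses known chemistry only. Reduction with i-Bu2AlH (CH2Cl2, −78 °C) takes the ethyl ester and the 12-acetate to the (2Z,6E)-allylic diol F1 with the oxirane intact. Ac2O/pyridine/DMAP gives the diacetate F2, in which C5=C10 is an ordinary electron-rich trisubstituted alkene. F2 is cyclised under the established conditions for 2,3-epoxypolyprenes (Cp2TiCl2 2.2 equiv, Mn powder, THF, rt, aqueous work-up), where both intermediate radicals are tertiary alkyl radicals, to the 3β-hydroxy decalin diacetate F3. Dess–Martin oxidation gives the 3-ketone F4, LiBH(s-Bu)3 the 3α-alcohol F5, and mCPBA the 8α,17-oxirane F6. LiAlH4 on F6 cleaves both acetates and opens the oxirane at C17, and the sequence comes back to the route at tetraol 28.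

2. Step 8. Transfer of the alkenyl group from the alanate to the substituted oxirane may be slow, so that alkyl transfer or Lewis-acid-induced rearrangement of the oxirane takes over. The fallback sets out from 11 and 9. The alane 12 is made as before and quenched with I2 to the (E)-vinyl iodide F7. Iodine–lithium exchange (t-BuLi, Et2O, −78 °C) gives the alkenyllithium F8, which is added to 9 in the presence of BF3·OEt2 at −78 °C and opens the oxirane at its CH2 terminus. The fallback comes back to the route at 14.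

3. Step 3. Methyl may be delivered mainly to the wrong face of the ketone (attack through a non-chelated Felkin-type or a six-membered chelate arrangement), and the enone may be lost to conjugate addition or polymerisation. The fallback sets out from 2 and inverts the order of the two additions. MeMgBr on 2 gives the stable methyl ketone F9, and vinylmagnesium bromide 3 is then added to F9 (THF, −78 °C). For a given facial preference of the dioxolane ketone, exchanging the resident and the incoming group gives the opposite configuration at C13, and the sensitive vinyl ketone is avoided. The fallback comes back to the route at 5.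

**Further compounds**
F1 | step 15 | (2Z,6E,9R,10S)-2-{2-[(2S)-3,3-dimethyloxiran-2-yl]ethyl}-10-(4-methoxybenzyloxy)-6,10-dimethyldodeca-2,6,11-triene-1,9-diol | OC/C(CC[C@@H]1OC1(C)C)=C\CC/C(C)=C/C[C@@H](O)[C@@](C)(OCc1ccc(OC)cc1)C=C
F2 | step 15 | (2Z,6E,9R,10S)-2-{2-[(2S)-3,3-dimethyloxiran-2-yl]ethyl}-10-(4-methoxybenzyloxy)-6,10-dimethyldodeca-2,6,11-triene-1,9-diyl diacetate | CC(=O)OC/C(CC[C@@H]1OC1(C)C)=C\CC/C(C)=C/C[C@@H](OC(C)=O)[C@@](C)(OCc1ccc(OC)cc1)C=C
F3 | step 15 | (12R,13S)-3β-hydroxy-13-(4-methoxybenzyloxy)labda-8(17),14-diene-12,20-diyl diacetate | C=C[C@](C)(OCc1ccc(OC)cc1)[C@@H](C[C@@H]1[C@@]2(COC(C)=O)CC[C@H](O)C(C)(C)[C@@H]2CCC1=C)OC(C)=O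
F4 | step 15 | (12R,13S)-13-(4-methoxybenzyloxy)-3-oxolabda-8(17),14-diene-12,20-diyl diacetate | C=C[C@](C)(OCc1ccc(OC)cc1)[C@@H](C[C@@H]1[C@@]2(COC(C)=O)CCC(=O)C(C)(C)[C@@H]2CCC1=C)OC(C)=O
F5 | step 15 | (12R,13S)-3α-hydroxy-13-(4-methoxybenzyloxy)labda-8(17),14-diene-12,20-diyl diacetate | C=C[C@](C)(OCc1ccc(OC)cc1)[C@@H](C[C@@H]1[C@@]2(COC(C)=O)CC[C@@H](O)C(C)(C)[C@@H]2CCC1=C)OC(C)=O
F6 | step 15 | (12R,13S)-8α,17-epoxy-3α-hydroxy-13-(4-methoxybenzyloxy)labd-14-ene-12,20-diyl diacetate | C=C[C@](C)(OCc1ccc(OC)cc1)[C@@H](C[C@@H]1[C@@]2(COC(C)=O)CC[C@@H](O)C(C)(C)[C@@H]2CC[C@]13CO3)OC(C)=O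
F7 | step 8 | tert-butyl{[(4E)-5-iodo-4-methylpent-4-en-1-yl]oxy}dimethylsilane | I/C=C(\C)CCCO[Si](C)(C)C(C)(C)C
F8 | step 8 | [(1E)-5-(tert-butyldimethylsilyloxy)-2-methylpent-1-en-1-yl]lithium | [Li]/C=C(\C)CCCO[Si](C)(C)C(C)(C)C
F9 | step 3 | (R)-1-(2,2-dimethyl-1,3-dioxolan-4-yl)ethan-1-one | CC(=O)[C@H]1COC(C)(C)O1
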